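**Plan**

Unit 1 is the 7-methoxyflavone joined through C6 and unit 2 is the flavone joined through C8. The target is the 7-O-methyl ether of 6,8''-biapigenin.
Enabling feature: ring A of unit 2 is a benzene oxygenated at C5, C7 and C8a. Its axis carbon C8 stands between the oxygen-bearing C7 and C8a, which is the place the substituted carbon of an ynol ether takes when a vinylketene is annulated onto it.
Cuts, in retrosynthetic order: O1–C2, C2–C3 and C4–C4a of the unit 2 pyranone. Then C8–C8a, C6–C7 and C4a–C8a of unit 2 ring A, which reduces the biaryl axis to an aryl–alkynyl bond. Then that bond at C6 of unit 1, and O1–C2/C2–C3 of the unit 1 pyranone.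
Forward: unit 1 pyranone (chalcone, oxidative closure), C6 iodide, ethynyl, siloxyethynyl, ring A of unit 2 by benzannulation, unit 2 pyranone (acetylation, chalcone, oxidative closure), then global dealkylation that spares the 7-OMe.
Stereochemistry: there is no stereocentre. The E-alkenes of both chalcones vanish on ring closure and the hindered axis forms as a racemate.

Key step: step 9

Assumption: the target SMILES carries no axial descriptor, so the racemic mixture of atropisomers about the tetra-ortho-substituted axis is taken as the goal.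

**Step 1**
Reactants: 1 1-(2,6-dihydroxy-4-methoxyphenyl)ethanone; 2 4-(benzyloxy)benzaldehyde
Product: 3 (E)-3-[4-(benzyloxy)phenyl]-1-(2,6-dihydroxy-4-methoxyphenyl)prop-2-en-1-one
Conditions: KOH (50% aq, excess), EtOH, rt; then 1 M HCl, 0 °C
Reagents that add atoms: none
Why: Claisen–Schmidt condensation, in which only the methyl ketone can enolise, so crossed aldol addition and E1cB loss of water should give the thermodynamically preferred E-enone, concentrated base making up for the low C–H acidity of the bis-phenoxide, and partial ring closure on work-up does no harm because the next step closes that ring anyway.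

**Step 2**
Reactants: 3 (E)-3-[4-(benzyloxy)phenyl]-1-(2,6-dihydroxy-4-methoxyphenyl)prop-2-en-1-one
Product: 4 2-[4-(benzyloxy)phenyl]-5-hydroxy-7-methoxychromen-4-one
Conditions: I2 (10 mol %), DMSO, 130 °C
Reagents that add atoms: none
Why: I2/DMSO oxidative cyclisation of a 2'-hydroxychalcone (6-endo oxa-Michael closure, iodination, loss of HI, DMSO re-oxidising HI), in which the two ortho hydroxyls of 3 are equivalent so only one flavone can arise and the non-chelated aryl benzyl ether is tolerated.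

**Step 3**
Reactants: 4 2-[4-(benzyloxy)phenyl]-5-hydroxy-7-methoxychromen-4-one
Product: 5 2-[4-(benzyloxy)phenyl]-5-hydroxy-6-iodo-7-methoxychromen-4-one
Conditions: NIS (1.05 equiv), DMF, rt, dark
Reagents that add atoms: N-iodosuccinimide, O=C1CCC(=O)N1I
Why: Electrophilic aromatic iodination, in which 5-hydroxy-7-alkoxyflavones with a free chelated 5-OH are attacked under neutral conditions at C6 and not at C8, ring A being far more electron-rich than ring B or the pyranone.

**Step 4**
Reactants: 5 2-[4-(benzyloxy)phenyl]-5-hydroxy-6-iodo-7-methoxychromen-4-one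
Product: 6 5-(benzyloxy)-2-[4-(benzyloxy)phenyl]-6-iodo-7-methoxychromen-4-one
Conditions: BnBr (1.5 equiv), K2CO3, DMF, 70 °C
Reagents that add atoms: benzyl bromide, BrCc1ccccc1
Why: Williamson etherification, which needs a polar solvent and heat because the 5-OH is hydrogen-bonded to C4=O and flanked by iodine, and which removes the acidic proton that would quench the lithium reagents of step 7.

**Step 5**
Reactants: 6 5-(benzyloxy)-2-[4-(benzyloxy)phenyl]-6-iodo-7-methoxychromen-4-one; 7 ethynyltrimethylsilane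
Product: 8 5-(benzyloxy)-2-[4-(benzyloxy)phenyl]-7-methoxy-6-[(trimethylsilyl)ethynyl]chromen-4-one
Conditions: PdCl2(PPh3)2 (5 mol %), CuI (10 mol %), Et3N/DMF, 60 °C
Reagents that add atoms: none
Why: Sonogashira coupling, in which the aryl iodide adds readily to zerovalent palladium and the linear alkynyl partner fits between the two ortho alkoxy groups, as known for 2,6-dialkoxyiodoarenes and 6-iodoflavones.

**Step 6**
Reactants: 8 5-(benzyloxy)-2-[4-(benzyloxy)phenyl]-7-methoxy-6-[(trimethylsilyl)ethynyl]chromen-4-one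
Product: 9 5-(benzyloxy)-2-[4-(benzyloxy)phenyl]-6-ethynyl-7-methoxychromen-4-one
Conditions: K2CO3 (0.2 equiv), MeOH/CH2Cl2, rt
Reagents that add atoms: none
Why: Methoxide-catalysed protodesilylation of an alkynylsilane, mild enough to leave the pyranone and the benzyl ethers untouched.

**Step 7**
Reactants: 9 5-(benzyloxy)-2-[4-(benzyloxy)phenyl]-6-ethynyl-7-methoxychromen-4-one
Product: 12 5-(benzyloxy)-2-[4-(benzyloxy)phenyl]-7-methoxy-6-[(triisopropylsiloxy)ethynyl]chromen-4-one, via lithium acetylide 10 (not isolated), via lithium ynolate 11 (not isolated)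
Conditions: t-BuOOH (in decane, 1.1 equiv), LiN(SiMe3)2 (2.2 equiv), THF, −78 → 0 °C; then TIPSOTf (1.2 equiv), −78 → 0 °C
Reagents that add atoms: tert-butyl hydroperoxide, CC(C)(C)OO; triisopropylsilyl trifluoromethanesulfonate, CC(C)[Si](OS(=O)(=O)C(F)(F)F)(C(C)C)C(C)C
Why: Oxenoid oxidation of a lithium acetylide with LiOOt-Bu followed by O-silylation of the ynolate, in which the acetylide carbon displaces tert-butoxide from the peroxide oxygen, the bulky silyl triflate reacts at oxygen of the ambident ynolate, and the non-nucleophilic amide base together with the poor acceptor character of the vinylogous-ester pyranone should spare the flavone.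

**Step 8**
Reactants: 13 ethoxyacetylene
Product: 14 3-ethoxycyclobut-2-en-1-one
Conditions: ketene gas (acetone pyrolysis, ketene generator), CH2Cl2, 0 °C → rt; distillation
Reagents that add atoms: ketene, C=C=O
Why: Thermal [2+2] cycloaddition of ketene with an ynol ether, in which the nucleophilic CH terminus of ethoxyacetylene bonds to the ketene carbonyl carbon and so places the ethoxy group at C3 of the cyclobutenone.

**Step 9**
Reactants: 12 5-(benzyloxy)-2-[4-(benzyloxy)phenyl]-7-methoxy-6-[(triisopropylsiloxy)ethynyl]chromen-4-one; 14 3-ethoxycyclobut-2-en-1-one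
Product: 19 5-(benzyloxy)-2-[4-(benzyloxy)phenyl]-6-[4-ethoxy-2-hydroxy-6-(triisopropylsiloxy)phenyl]-7-methoxychromen-4-one, via 3-ethoxyvinylketene 15 (not isolated), via vinylcyclobutenone adduct 16 (not isolated), via dienylketene 17 (not isolated), via cyclohexadienone tautomer 18 (not isolated)
Conditions: 14 (3 equiv, in portions), toluene, sealed tube, 110 °C, then 140 °C
Reagents that add atoms: none
Why: Heat opens 14 by a four-electron conrotatory electrocyclic reaction to vinylketene 15, which adds [2+2] across the triple bond of 12 to give 16 and thereby forms C8–C8a and C6–C7 of unit 2. Adduct 16 opens in the same way to dienylketene 17, whose six-electron disrotatory electrocyclisation forms C4a–C8a and closes ring A of unit 2 as dienone 18, and enolisation gives phenol 19 with every atom of both partners retained. The closest known reaction type is the Danheiser benzannulation of cyclobutenones with trialkylsiloxyalkynes to mono-silylated resorcinols, applied here to an aryl-substituted and doubly ortho-flanked alkyne. The selectivity needed is the regiochemistry of the [2+2] step: donation from the siloxy oxygen makes the flavone-bearing alkyne carbon the nucleophilic terminus, so it bonds to the electrophilic ketene carbonyl carbon, which puts the free OH on C8a, the silyl ether on C7 and the ethyl ether on C5. No stereocentre persists, since the sp3 carbon of 16 is erased on ring opening and the axis forms as a racemate. Because C8 is still linear when its new bonds are made, the crowding of four ortho substituents builds up only in the exergonic aromatisation, and the pyranone, methyl and benzyl ethers are inert to neutral thermolysis.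

**Step 10**
Reactants: 19 5-(benzyloxy)-2-[4-(benzyloxy)phenyl]-6-[4-ethoxy-2-hydroxy-6-(triisopropylsiloxy)phenyl]-7-methoxychromen-4-one
Product: 20 6-[3-acetyl-4-ethoxy-2-hydroxy-6-(triisopropylsiloxy)phenyl]-5-(benzyloxy)-2-[4-(benzyloxy)phenyl]-7-methoxychromen-4-one
Conditions: Ac2O (1.5 equiv), BF3·OEt2 (3 equiv), CH2Cl2, 0 °C → rt; then sat. aq NaHCO3
Reagents that add atoms: acetic anhydride, CC(=O)OC(C)=O
Why: Friedel–Crafts acetylation of a phloroglucinol-type ring, in which C4a of unit 2 lies between OH and OEt and gives the chelated ortho-hydroxy ketone whereas C6 is screened by the triisopropylsilyl group, and the carbonyl-deactivated rings of unit 1 do not compete.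

**Step 11**
Reactants: 20 6-[3-acetyl-4-ethoxy-2-hydroxy-6-(triisopropylsiloxy)phenyl]-5-(benzyloxy)-2-[4-(benzyloxy)phenyl]-7-methoxychromen-4-one
Product: 22 6-[3-acetyl-6-(benzyloxy)-4-ethoxy-2-hydroxyphenyl]-5-(benzyloxy)-2-[4-(benzyloxy)phenyl]-7-methoxychromen-4-one, via caesium phenoxide 21 (not isolated)
Conditions: CsF (1.5 equiv), BnBr (1.1 equiv), DMF, rt
Reagents that add atoms: benzyl bromide, BrCc1ccccc1
Why: Fluoride desilylation with in situ Williamson benzylation (direct conversion of an aryl silyl ether into an aryl alkyl ether), in which the phenoxide released para to the acetyl group is alkylated while the chelated, doubly flanked 2-OH stays free, the exchange being made because a silyl ether para to a ketone would not last in the KOH of step 12.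

**Step 12**
Reactants: 22 6-[3-acetyl-6-(benzyloxy)-4-ethoxy-2-hydroxyphenyl]-5-(benzyloxy)-2-[4-(benzyloxy)phenyl]-7-methoxychromen-4-one; 2 4-(benzyloxy)benzaldehyde
Product: 23 5-(benzyloxy)-6-{6-(benzyloxy)-3-[(E)-3-(4-(benzyloxy)phenyl)prop-2-enoyl]-4-ethoxy-2-hydroxyphenyl}-2-[4-(benzyloxy)phenyl]-7-methoxychromen-4-one
Conditions: KOH (50% aq), EtOH/THF, rt; then 1 M HCl, 0 °C
Reagents that add atoms: none
Why: Claisen–Schmidt condensation of a 2-hydroxy-4,6-dialkoxyacetophenone, the standard substrate class for this reaction, giving the E-enone by E1cB dehydration at a temperature at which hydroxide attack on the fully substituted flavone of unit 1 is slow.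

**Step 13**
Reactants: 23 5-(benzyloxy)-6-{6-(benzyloxy)-3-[(E)-3-(4-(benzyloxy)phenyl)prop-2-enoyl]-4-ethoxy-2-hydroxyphenyl}-2-[4-(benzyloxy)phenyl]-7-methoxychromen-4-one
Product: 24 5,4',7'',4'''-tetra-O-benzyl-5''-O-ethyl-7-O-methyl-6,8''-biapigenin
Conditions: I2 (10 mol %), DMSO, 130 °C
Reagents that add atoms: none
Why: I2/DMSO oxidative cyclisation of a 2'-hydroxychalcone, in which the only free hydroxyl is the one on C8a next to the axis, so 6-endo closure can give nothing but the 8-linked flavone, as known for pyranone construction beside a biaryl axis in biflavone work.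

**Step 14**
Reactants: 24 5,4',7'',4'''-tetra-O-benzyl-5''-O-ethyl-7-O-methyl-6,8''-biapigenin
Product: 25 6-[5,7-dihydroxy-2-(4-hydroxyphenyl)-4-oxochromen-8-yl]-5-hydroxy-2-(4-hydroxyphenyl)-7-methoxychromen-4-one (target)
Conditions: BCl3 (1 M in CH2Cl2, excess), C6HMe5 (excess), CH2Cl2, −78 °C → rt; then 1 M aq HCl/THF
Reagents that add atoms: none
Why: BCl3 ether cleavage with pentamethylbenzene as cation scavenger, in which the four benzyl ethers fall at low temperature without C-benzylation of the electron-rich rings, the 5''-ethyl ether is cleaved on warming through boron chelation to the peri carbonyl, and the 7-OMe has no neighbouring carbonyl and should stay.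

**Compound list**

1 | 1-(2,6-dihydroxy-4-methoxyphenyl)ethanone | COc1cc(O)c(C(C)=O)c(O)c1 | starting material
2 | 4-(benzyloxy)benzaldehyde | O=Cc1ccc(OCc2ccccc2)cc1 | starting material
3 | (E)-3-[4-(benzyloxy)phenyl]-1-(2,6-dihydroxy-4-methoxyphenyl)prop-2-en-1-one | COc1cc(O)c(C(=O)/C=C/c2ccc(OCc3ccccc3)cc2)c(O)c1 | intermediate
4 | 2-[4-(benzyloxy)phenyl]-5-hydroxy-7-methoxychromen-4-one | COc1cc2oc(-c3ccc(OCc4ccccc4)cc3)cc(=O)c2c(O)c1 | intermediate
5 | 2-[4-(benzyloxy)phenyl]-5-hydroxy-6-iodo-7-methoxychromen-4-one | COc1cc2oc(-c3ccc(OCc4ccccc4)cc3)cc(=O)c2c(O)c1I | intermediate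
6 | 5-(benzyloxy)-2-[4-(benzyloxy)phenyl]-6-iodo-7-methoxychromen-4-one | COc1cc2oc(-c3ccc(OCc4ccccc4)cc3)cc(=O)c2c(OCc2ccccc2)c1I | intermediate
7 | ethynyltrimethylsilane | C#C[Si](C)(C)C | starting material
8 | 5-(benzyloxy)-2-[4-(benzyloxy)phenyl]-7-methoxy-6-[(trimethylsilyl)ethynyl]chromen-4-one | COc1cc2oc(-c3ccc(OCc4ccccc4)cc3)cc(=O)c2c(OCc2ccccc2)c1C#C[Si](C)(C)C | intermediate
9 | 5-(benzyloxy)-2-[4-(benzyloxy)phenyl]-6-ethynyl-7-methoxychromen-4-one | COc1cc2oc(-c3ccc(OCc4ccccc4)cc3)cc(=O)c2c(OCc2ccccc2)c1C#C | intermediate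
10 | lithium acetylide of 9 | COc1cc2oc(-c3ccc(OCc4ccccc4)cc3)cc(=O)c2c(OCc2ccccc2)c1C#C[Li] | intermediate
11 | lithium ynolate (lithium 2-aryl-ethynolate, aryl = flavon-6-yl of 9) | COc1cc2oc(-c3ccc(OCc4ccccc4)cc3)cc(=O)c2c(OCc2ccccc2)c1C#C[O-].[Li+] | intermediate
12 | 5-(benzyloxy)-2-[4-(benzyloxy)phenyl]-7-methoxy-6-[(triisopropylsiloxy)ethynyl]chromen-4-one | COc1cc2oc(-c3ccc(OCc4ccccc4)cc3)cc(=O)c2c(OCc2ccccc2)c1C#CO[Si](C(C)C)(C(C)C)C(C)C | intermediate
13 | ethoxyacetylene | C#COCC | starting material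
14 | 3-ethoxycyclobut-2-en-1-one | CCOC1=CC(=O)C1 | intermediate
15 | 3-ethoxybuta-1,3-dien-1-one (3-ethoxyvinylketene) | C=C(OCC)C=C=O | intermediate
16 | 2-(flavon-6-yl)-4-(1-ethoxyethenyl)-3-(triisopropylsiloxy)cyclobut-2-en-1-one, racemic (flavon-6-yl as in 12) | COc1cc2oc(-c3ccc(OCc4ccccc4)cc3)cc(=O)c2c(OCc2ccccc2)c1C1=C(O[Si](C(C)C)(C(C)C)C(C)C)C(C(=C)OCC)C1=O | intermediate
17 | 2-(flavon-6-yl)-5-ethoxy-3-(triisopropylsiloxy)hexa-1,3,5-trien-1-one, ketene and ethoxyvinyl groups cis on the central double bond | COc1cc2oc(-c3ccc(OCc4ccccc4)cc3)cc(=O)c2c(OCc2ccccc2)c1C(=C=O)/C(O[Si](C(C)C)(C(C)C)C(C)C)=C\C(=C)OCC | intermediate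
18 | 2-(flavon-6-yl)-5-ethoxy-3-(triisopropylsiloxy)cyclohexa-2,4-dien-1-one | COc1cc2oc(-c3ccc(OCc4ccccc4)cc3)cc(=O)c2c(OCc2ccccc2)c1C1=C(O[Si](C(C)C)(C(C)C)C(C)C)C=C(OCC)CC1=O | intermediate
19 | 5-(benzyloxy)-2-[4-(benzyloxy)phenyl]-6-[4-ethoxy-2-hydroxy-6-(triisopropylsiloxy)phenyl]-7-methoxychromen-4-one | COc1cc2oc(-c3ccc(OCc4ccccc4)cc3)cc(=O)c2c(OCc2ccccc2)c1-c1c(O)cc(OCC)cc1O[Si](C(C)C)(C(C)C)C(C)C | intermediate
20 | 6-[3-acetyl-4-ethoxy-2-hydroxy-6-(triisopropylsiloxy)phenyl]-5-(benzyloxy)-2-[4-(benzyloxy)phenyl]-7-methoxychromen-4-one | COc1cc2oc(-c3ccc(OCc4ccccc4)cc3)cc(=O)c2c(OCc2ccccc2)c1-c1c(O)c(C(C)=O)c(OCC)cc1O[Si](C(C)C)(C(C)C)C(C)C | intermediate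
21 | caesium phenoxide from desilylation of 20 | COc1cc2oc(-c3ccc(OCc4ccccc4)cc3)cc(=O)c2c(OCc2ccccc2)c1-c1c(O)c(C(C)=O)c(OCC)cc1[O-].[Cs+] | intermediate
22 | 6-[3-acetyl-6-(benzyloxy)-4-ethoxy-2-hydroxyphenyl]-5-(benzyloxy)-2-[4-(benzyloxy)phenyl]-7-methoxychromen-4-one | COc1cc2oc(-c3ccc(OCc4ccccc4)cc3)cc(=O)c2c(OCc2ccccc2)c1-c1c(O)c(C(C)=O)c(OCC)cc1OCc1ccccc1 | intermediate
23 | 5-(benzyloxy)-6-{6-(benzyloxy)-3-[(E)-3-(4-(benzyloxy)phenyl)prop-2-enoyl]-4-ethoxy-2-hydroxyphenyl}-2-[4-(benzyloxy)phenyl]-7-methoxychromen-4-one | COc1cc2oc(-c3ccc(OCc4ccccc4)cc3)cc(=O)c2c(OCc2ccccc2)c1-c1c(O)c(C(=O)/C=C/c2ccc(OCc3ccccc3)cc2)c(OCC)cc1OCc1ccccc1 | intermediate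
24 | 5,4',7'',4'''-tetra-O-benzyl-5''-O-ethyl-7-O-methyl-6,8''-biapigenin | COc1cc2oc(-c3ccc(OCc4ccccc4)cc3)cc(=O)c2c(OCc2ccccc2)c1-c1c(OCc2ccccc2)cc(OCC)c2c(=O)cc(-c3ccc(OCc4ccccc4)cc3)oc12 | intermediate
25 | 6-[5,7-dihydroxy-2-(4-hydroxyphenyl)-4-oxochromen-8-yl]-5-hydroxy-2-(4-hydroxyphenyl)-7-methoxychromen-4-one (CNP0246647.0) | COc1cc2oc(-c3ccc(O)cc3)cc(=O)c2c(O)c1-c1c(O)cc(O)c2c(=O)cc(-c3ccc(O)cc3)oc12 | target

**Step count**

Total step count: 14.
Longest linear sequence: 13 steps (steps 1–7 and 9–14). Step 8 lies on a side branch.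

**Steps most likely to fail**

**Step 9.**
- What may go wrong: The alkoxy-stabilised cyclobutenone may open only slowly. Dimerisation of the vinylketene, acylation of the product phenol by excess ketene, or thermal decay of the ynol silyl ether could then outrun the [2+2] addition to the doubly flanked triple bond. The final electrocyclisation may also be held back as strain builds around the axis.
- Fallback: The axis would be made by cross-coupling of two complete flavones, setting out from iodide 6.
  - Commercial apigenin would be perbenzylated (BnBr, K2CO3, DMF, 80 °C) to 5,7-bis(benzyloxy)-2-[4-(benzyloxy)phenyl]chromen-4-one F1.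
  - Iodination (NIS, cat. CF3CO2H, MeCN) occurs at C8, as is usual once the 5-oxygen is capped, and gives 8-iodo-tri-O-benzylapigenin F2.
  - Miyaura borylation (B2pin2, PdCl2(dppf), KOAc, dioxane, 90 °C) gives the 8-pinacolboronate of tri-O-benzylapigenin F3.
  - Suzuki–Miyaura coupling of the boronate with 6 (Pd2(dba)3, SPhos, K3PO4, toluene/H2O, 100 °C) would give 5,4',5'',7'',4'''-penta-O-benzyl-7-O-methyl-6,8''-biapigenin F4.
  - Under the conditions of step 14 this product comes back to the route at target 25.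

**Step 7.**
- What may go wrong: During the warm-up to 0 °C the acetylide, the ynolate or the peroxide anion may add to the pyranone of a second molecule. Excess silyl triflate may activate the C4 carbonyl. Silylation may occur at carbon, and the product may hydrolyse on silica.
- Fallback: The ynolate would be released cold from an alkynyl sulfonate, with no peroxide and no warm acetylide stage, setting out from alkyne 9.
  - Heating 9 with PhI(OH)OTs (CHCl3, reflux) should give the alkynyl(phenyl)iodonium tosylate F5.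
  - Catalytic CuOTf in MeCN converts this salt into the alkynyl 4-toluenesulfonate F6.
  - MeLi (THF, −78 °C) attacks sulfur and sets free lithium ynolate 11.
  - Silylation in the same flask with TIPSOTf rejoins the route at 12.

**Step 10.**
- What may go wrong: The Lewis acid may strip the silyl ether or the peri benzyl ether. Acylation may stop at oxygen of the hindered phenol, or attack may drift to C6 of unit 2.
- Fallback: The carbon would be brought in by a strictly ortho-directed, base-mediated reaction, setting out from phenol 19.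
  - Casnati–Skattebøl formylation (MgCl2, Et3N, paraformaldehyde, MeCN, reflux) delivers formaldehyde within the magnesium phenoxide and should give the 3-formyl analogue of 20 F7.
  - The aldehyde-selective reagent MeTi(OiPr)3 (THF, −30 → 0 °C) would give the 3-(1-hydroxyethyl) analogue of 20 F8.
  - MnO2 (CH2Cl2, rt) oxidises the benzylic alcohol and comes back to the route at 20.

**Further compounds**

F1 | step 9 | 5,7-bis(benzyloxy)-2-[4-(benzyloxy)phenyl]chromen-4-one | O=c1cc(-c2ccc(OCc3ccccc3)cc2)oc2cc(OCc3ccccc3)cc(OCc3ccccc3)c12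
F2 | step 9 | 5,7-bis(benzyloxy)-2-[4-(benzyloxy)phenyl]-8-iodochromen-4-one | O=c1cc(-c2ccc(OCc3ccccc3)cc2)oc2c(I)c(OCc3ccccc3)cc(OCc3ccccc3)c12
F3 | step 9 | 5,7-bis(benzyloxy)-2-[4-(benzyloxy)phenyl]-8-(4,4,5,5-tetramethyl-1,3,2-dioxaborolan-2-yl)chromen-4-one | O=c1cc(-c2ccc(OCc3ccccc3)cc2)oc2c(B3OC(C)(C)C(C)(C)O3)c(OCc3ccccc3)cc(OCc3ccccc3)c12
F4 | step 9 | 5,4',5'',7'',4'''-penta-O-benzyl-7-O-methyl-6,8''-biapigenin | COc1cc2oc(-c3ccc(OCc4ccccc4)cc3)cc(=O)c2c(OCc2ccccc2)c1-c1c(OCc2ccccc2)cc(OCc2ccccc2)c2c(=O)cc(-c3ccc(OCc4ccccc4)cc3)oc12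
F5 | step 7 | [2-(flavon-6-yl)ethynyl](phenyl)iodonium 4-toluenesulfonate (flavon-6-yl as in 9) | COc1cc2oc(-c3ccc(OCc4ccccc4)cc3)cc(=O)c2c(OCc2ccccc2)c1C#C[I+]c1ccccc1.Cc1ccc(S(=O)(=O)[O-])cc1
F6 | step 7 | 2-(flavon-6-yl)ethynyl 4-toluenesulfonate (flavon-6-yl as in 9) | COc1cc2oc(-c3ccc(OCc4ccccc4)cc3)cc(=O)c2c(OCc2ccccc2)c1C#COS(=O)(=O)c1ccc(C)cc1
F7 | step 10 | 5-(benzyloxy)-2-[4-(benzyloxy)phenyl]-6-[4-ethoxy-3-formyl-2-hydroxy-6-(triisopropylsiloxy)phenyl]-7-methoxychromen-4-one | COc1cc2oc(-c3ccc(OCc4ccccc4)cc3)cc(=O)c2c(OCc2ccccc2)c1-c1c(O)c(C=O)c(OCC)cc1O[Si](C(C)C)(C(C)C)C(C)C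
F8 | step 10 | 5-(benzyloxy)-2-[4-(benzyloxy)phenyl]-6-[4-ethoxy-2-hydroxy-3-(1-hydroxyethyl)-6-(triisopropylsiloxy)phenyl]-7-methoxychromen-4-one (mixture of stereoisomers) | COc1cc2oc(-c3ccc(OCc4ccccc4)cc3)cc(=O)c2c(OCc2ccccc2)c1-c1c(O)c(C(C)O)c(OCC)cc1O[Si](C(C)C)(C(C)C)C(C)C
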